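The data are calculated with made-up constants, and the scatter is random.

Count the partner.

all flasks: precatalyst 7.2 mol%

| flask | left-handed substrate | right-handed substrate | partner | protic impurity | temperature | remark | time |
|---|---|---|---|---|---|---|---|
| Monday's | 0.056 M | 0.056 M | 1.1 equiv | 2.8 mM | 5 °C | run made earlier |  |
| Wednesday's | 0.056 M | 0.056 M | 1.1 equiv | 4.2 mM | 16 °C | run made earlier |  |
| Saturday's | 0.11 M | 0.11 M | 1.1 equiv | 5.6 mM | 5 °C | run made earlier |  |
| cedar | 0.056 M | 0.056 M | 1.10 equiv | 5.60 mM | 20 °C |  | 25 min |
| ash | 0.056 M | 0.056 M | 1.10 equiv | 5.60 mM |  | at 0 °C until 5.0 min, from then on at 20 °C | 25 min |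
| maple | 0.056 M | 0.056 M | 1.10 equiv | 5.60 mM | 0 °C |  | 25 min |

| run | time / min | left-handed product / % | left-handed substrate / % |
|---|---|---|---|
| Monday's | 3.00 | 13.8 | 35.4 |
| Monday's | 10.0 | 29.0 | 19.4 |
| Monday's | 15.0 | 31.5 | 18.1 |
| Monday's | 30.0 | 31.8 | 17.9 |
| Monday's | 40.0 | 30.1 | 20.2 |
| Monday's | 50.0 | 31.5 | 17.3 |
| Wednesday's | 4.00 | 28.6 | 22.1 |
| Wednesday's | 8.00 | 29.9 | 18.7 |
| Wednesday's | 12.0 | 31.6 | 19.9 |
| Wednesday's | 15.0 | 30.8 | 20.6 |
| Wednesday's | 20.0 | 30.1 | 19.1 |
| Wednesday's | 25.0 | 30.9 | 20.4 |
| Saturday's | 10.0 | 31.7 | 18.3 |
| Saturday's | 20.0 | 30.2 | 20.9 |
| Saturday's | 30.0 | 31.1 | 17.2 |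
| Saturday's | 40.0 | 31.2 | 19.1 |
| Saturday's | 50.0 | 31.4 | 17.1 |

(standard deviation of a reading: 1 percentage point)

- which flask leads in amount of left-handed product, in percent of the left-handed substrate and right-handed substrate together charged ("all alike" within 1.5 percentage points) (cedar / ash / maple / all alike)
- how much left-handed product is there at the end, in percent of the left-handed substrate and right-handed substrate together charged: cedar
- how much left-handed product is there at the end, in percent of the left-handed substrate and right-handed substrate together charged: ash
- how much left-handed product is there at the end, in percent of the left-handed substrate and right-handed substrate together charged: maple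

- free catalyst is single-handed; left-handed substrate and right-handed substrate are mirror images of each other, charged as a racemate, each of them at the stated concentration
- the analysis behind the earlier runs scatters by 1 percentage point, standard deviation
- steps that have been proposed: partner + free catalyst + left-handed substrate -> free catalyst + left-handed product; partner + free catalyst + right-handed substrate -> free catalyst + right-handed product; free catalyst -> spent catalyst; partner + protic impurity -> quenched reagent; precatalyst -> free catalyst

In the proposed steps both substrates and the protic impurity consume partner, so we fold the charge of cedar, ash and maple into one number: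

β = (partner charged − protic impurity charged) / (both substrates charged) = 50.0%

We call β the partner budget, the part of the racemate that partner, the limiting reagent, can turn into product if the protic impurity takes partner for its whole charge.

Monday's budget is 52.5% and its plateau readings of left-handed product average 31.2%, so we read a left-handed share of the budget, φ, of 0.595.

Is one number enough? For Wednesday's warmer run, φβ gives 30.5% against a plateau mean of 30.7%. For Saturday's run, with twice Monday's charge, it gives 31.2% against 31.1%.

Time still has to be tested, and Wednesday reached at 4.00 min about what Monday reached at 10.0 min, a rough factor of 2.50 that we lay on temperature, though the impurity differs too. Stretching 15.0 min, Monday's first plateau reading, to maple's temperature by that factor gives roughly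

t ≈ 22.7 min

which is shorter than the 25 min allowed, though not by much. Our reckoning for each flask is therefore φβ = 29.7%, so we expect the flasks alike within 1.5 percentage points.

The forecast, with 29.6% for cedar, 29.6% for ash and 29.3% for maple, stands a little below ours and answers all alike, on the grounds that “the likely cause is partner exhaustion”.

The simulation gives 29.8% in cedar, 29.8% in ash and 30.2% in maple: all alike.

    partner + free catalyst + left-handed substrate → free catalyst + left-handed product (k = 130 /M²/s, Ea = 37.0 kJ/mol)
    partner + free catalyst + right-handed substrate → free catalyst + right-handed product (k = 79.0 /M²/s, Ea = 40.0 kJ/mol)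
    free catalyst → spent catalyst (k = 0.00290 /s, Ea = 82.0 kJ/mol)
    partner + protic impurity → quenched reagent (k = 0.360 /M/s, Ea = 39.0 kJ/mol)
    precatalyst → free catalyst (k = 0.0120 /s, Ea = 74.0 kJ/mol)
    (constants at 20 °C)

In maple the two products together stand at 50.3% against a budget of 50.0%, with partner at 0.239% and protic impurity at 9.06% of their charges. Maple had half of its left-handed product's turnover behind it at 4.95 min, much earlier than the 25 min allowed.

For a neighbour of maple charged with 0.280 equiv of partner, β is 9.00%. That flask holds 7.61% left-handed and 4.38% right-handed product, 12.0% together, with partner at 0% and 0.00224 M of quenched reagent, and counting that amount as the impurity's share brings β to 12.0%.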